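**Retrosynthetic overview**
1. The cage is opened at three C–C bonds in one pot: C3–CH(ring fusion) and CMe2–CH(iPr) by a Bu3SnH radical 7-exo/5-exo cascade from a C3 chloride, and C1–C8 by cationic enol alkylation from a tertiary alcohol. This leads back to a monocyclic, dearomatised chloro-triketone.
2. Ring order: the trione ring is the purchased phloroglucinol ring; then the second ring of the bicyclo[3.3.1] core (cation), the seven-membered ring and the cyclopentane (radicals).
3. The monocycle comes from 2,4,6-trihydroxybenzophenone by C-alkylation with a hydrated (S)-lavandulyl iodide, ring chlorination, dearomatising geranylation and prenylation at the chlorinated carbon. The chlorine steers the alkylations, blocks C3 during the cation step and is the radical precursor.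
4. The iodide (C6–C8 and the C7 stereocentre) comes from an Evans deconjugative alkylation of a senecioyl imide with prenyl bromide, then reduction, Markovnikov hydration and iodination.

Assumption: locants follow the usual PPAP numbering (C1 benzoyl-bearing bridgehead, C2/C4/C9 carbonyls, C3 between C2 and C4, C5 geranyl-bearing bridgehead, C6 CH2, C7 CH, C8 CMe2), also for monocyclic precursors, and each enolisable compound is written as one tautomer.

**Route**

Step 1
Reactants: 1 (4S)-4-benzyl-1,3-oxazolidin-2-one; 2 3-methylbut-2-enoyl chloride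
Product: 3 (4S)-4-benzyl-3-(3-methylbut-2-enoyl)-1,3-oxazolidin-2-one
Conditions: n-BuLi, THF, −78 °C; then 2, −78 to 0 °C
Reagents that add atoms: none
Why: N-acylation of the lithiated Evans oxazolidinone by an acid chloride is fast and clean at low temperature and forms no stereocentre.

Step 2
Reactants: 3 (4S)-4-benzyl-3-(3-methylbut-2-enoyl)-1,3-oxazolidin-2-one; 4 prenyl bromide (1-bromo-3-methylbut-2-ene)
Product: 5 (4S)-4-benzyl-3-[(2S)-5-methyl-2-(prop-1-en-2-yl)hex-4-enoyl]-1,3-oxazolidin-2-one
Conditions: NaN(SiMe3)2, THF, −78 °C; then 4, −78 to −20 °C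
Reagents that add atoms: none
Why: Evans asymmetric alkylation in its deconjugative form: γ-deprotonation gives the chelated dienolate, which is alkylated at the α-carbon on the face away from the benzyl group, setting the (2S) centre (later C7) while the alkene moves out of conjugation to give the isopropenyl group.

Step 3
Reactants: 5 (4S)-4-benzyl-3-[(2S)-5-methyl-2-(prop-1-en-2-yl)hex-4-enoyl]-1,3-oxazolidin-2-one
Product: 6 (S)-lavandulol [(2S)-5-methyl-2-(prop-1-en-2-yl)hex-4-en-1-ol]
Conditions: LiBH4, H2O (1 equiv), Et2O, 0 °C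
Reagents that add atoms: none
Why: Reductive cleavage of the N-acyl oxazolidinone by LiBH4 gives the primary alcohol and returns 1, and the non-conjugated α-centre does not epimerise.

Step 4
Reactants: 6 (S)-lavandulol
Product: 7 (3R)-3-(hydroxymethyl)-2,6-dimethylhept-5-en-2-ol
Conditions: Co(acac)2 (20 mol %), PhSiH3, O2 (1 atm), THF, rt
Reagents that add atoms: dioxygen, O=O
Why: Mukaiyama hydration (metal hydride hydrogen atom transfer, O2 capture, reduction) is Markovnikov and faster at the 1,1-disubstituted alkene than at the trisubstituted one, so the tertiary alcohol that becomes the C8 leaving group is installed without touching the stereocentre (its label changes from S to R by priority only).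

Step 5
Reactants: 7 (3R)-3-(hydroxymethyl)-2,6-dimethylhept-5-en-2-ol
Product: 8 (3S)-3-(iodomethyl)-2,6-dimethylhept-5-en-2-ol
Conditions: I2, PPh3, imidazole, CH2Cl2, 0 °C
Reagents that add atoms: iodine, I-I
Why: Garegg–Samuelsson (Appel-type) iodination converts only the primary alcohol because the tertiary one is too hindered to be displaced, and the stereocentre is untouched.

Step 6
Reactants: 9 2,4,6-trihydroxybenzophenone; 8 (3S)-3-(iodomethyl)-2,6-dimethylhept-5-en-2-ol
Product: 10 {2,4,6-trihydroxy-3-[(2R)-2-(2-hydroxypropan-2-yl)-5-methylhex-4-en-1-yl]phenyl}(phenyl)methanone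
Conditions: 9 (3 equiv), NaOH (2.5 equiv), H2O–MeOH 1:1, 60 °C, 48 h
Reagents that add atoms: none
Why: SN2 C-alkylation of the phloroglucinol phenoxide in a protic medium (C- over O-alkylation), with 9 in excess so that only one ring carbon reacts and no free hydroxide remains to close the iodo alcohol to an oxetane; the stereocentre is not involved.

Step 7
Reactants: 10 {2,4,6-trihydroxy-3-[(2R)-2-(2-hydroxypropan-2-yl)-5-methylhex-4-en-1-yl]phenyl}(phenyl)methanone
Product: 11 {3-chloro-2,4,6-trihydroxy-5-[(2R)-2-(2-hydroxypropan-2-yl)-5-methylhex-4-en-1-yl]phenyl}(phenyl)methanone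
Conditions: N-chlorosuccinimide (1.0 equiv), MeCN, 0 °C
Reagents that add atoms: N-chlorosuccinimide, O=C1CCC(=O)N1Cl
Why: Electrophilic aromatic chlorination takes the single free ring C–H of the very electron-rich triol far faster than the reagent attacks the isolated alkene, placing the chlorine that steers step 8, blocks C3 and later serves as radical precursor.

Step 8
Reactants: 11 {3-chloro-2,4,6-trihydroxy-5-[(2R)-2-(2-hydroxypropan-2-yl)-5-methylhex-4-en-1-yl]phenyl}(phenyl)methanone; 12 geranyl bromide [(2E)-1-bromo-3,7-dimethylocta-2,6-diene]; 4 prenyl bromide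
Product: 14 (4S,6RS)-2-benzoyl-6-chloro-4-[(2E)-3,7-dimethylocta-2,6-dien-1-yl]-3-hydroxy-4-[(2R)-2-(2-hydroxypropan-2-yl)-5-methylhex-4-en-1-yl]-6-(3-methylbut-2-en-1-yl)cyclohex-2-ene-1,5-dione, via dearomatised geranyl triketone 13 (not isolated)
Conditions: LiN(SiMe3)2 (3.1 equiv), toluene–THF 4:1, −20 °C; 12 (1.0 equiv), to 0 °C; then 4 (1.2 equiv), 0 °C to rt
Reagents that add atoms: none
Why: Two successive alkylative dearomatisation-type C-alkylations of the phenoxide/enolate in a weakly polar medium: geranyl bromide goes to the alkyl-bearing ring carbon (the chloro- and benzoyl-bearing carbons are less nucleophilic) and is expected to enter anti to C7, which the metal-bridged side-chain carbinol holds over one ring face, giving mainly the drawn C5 configuration, and prenyl bromide then alkylates the 2-chloro-1,3-dione carbon, the only one left, as a C3 epimer mixture that is planarised in step 9 (a minor C5 epimer cannot close the cage there and is removed).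

Step 9
Reactants: 14 (4S,6RS)-chloro-triketone from step 8
Product: 16 CNP0155129.3 (target cage), via bicyclic chloride 15 (not isolated)
Conditions: HCO2H, rt, 12 h; evaporate (toluene azeotrope); then Bu3SnH (1.3 equiv, syringe pump, 6 h), 2,2'-azobis(2-methylpropionitrile) (20 mol %), benzene (5 mM), 80 °C
Reagents that add atoms: none
Why: Proposed new method: formic acid ionises the tertiary alcohol to the C8 cation, which can form a C–C bond only at C1 of the acidic triketone enol because C3 is a blocked quaternary chloride and capture by oxygen or formate is reversible in this medium (closest known reaction type: biomimetic SN1 cationic cyclisation of dearomatised acylphloroglucinols to bicyclo[3.3.1]nonanetriones), the drawn C5/C7 pair forcing the C7 prenyl group endo and fixing C1; after the solvent change Bu3Sn• abstracts the C3 chlorine (closest known reaction types: Bu3SnH cyclisation of α-halo-1,3-dicarbonyls and Mn(OAc)3 cascades of bicyclic polyprenylated acylphloroglucinols), the planar C3 radical adds 7-exo-trig through its endo lobe to the CH end of the C7 prenyl alkene with the CMe2 radical turned toward the less hindered C5/C6 side (sets C3 and the ring-fusion CH), this radical closes 5-exo-trig on the C3 prenyl alkene through a Beckwith chair transition state that puts the isopropyl radical trans to the CH2 bridge (sets CH(iPr)), and Bu3SnH supplies the last hydrogen.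

**Compound list**
1 | (4S)-4-benzyl-1,3-oxazolidin-2-one | O=C1N[C@@H](Cc2ccccc2)CO1 | starting material
2 | 3-methylbut-2-enoyl chloride | CC(C)=CC(=O)Cl | starting material
3 | (4S)-4-benzyl-3-(3-methylbut-2-enoyl)-1,3-oxazolidin-2-one | CC(C)=CC(=O)N1[C@@H](Cc2ccccc2)COC1=O | intermediate
4 | prenyl bromide (1-bromo-3-methylbut-2-ene) | CC(C)=CCBr | starting material
5 | (4S)-4-benzyl-3-[(2S)-5-methyl-2-(prop-1-en-2-yl)hex-4-enoyl]-1,3-oxazolidin-2-one | CC(C)=CC[C@@H](C(C)=C)C(=O)N1[C@@H](Cc2ccccc2)COC1=O | intermediate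
6 | (S)-lavandulol, (2S)-5-methyl-2-(prop-1-en-2-yl)hex-4-en-1-ol | OC[C@H](C(C)=C)CC=C(C)C | intermediate
7 | (3R)-3-(hydroxymethyl)-2,6-dimethylhept-5-en-2-ol | OC[C@H](C(C)(C)O)CC=C(C)C | intermediate
8 | (3S)-3-(iodomethyl)-2,6-dimethylhept-5-en-2-ol | IC[C@H](C(C)(C)O)CC=C(C)C | intermediate
9 | 2,4,6-trihydroxybenzophenone | O=C(c1ccccc1)c1c(O)cc(O)cc1O | starting material
10 | {2,4,6-trihydroxy-3-[(2R)-2-(2-hydroxypropan-2-yl)-5-methylhex-4-en-1-yl]phenyl}(phenyl)methanone | O=C(c1ccccc1)c1c(O)cc(O)c(C[C@H](C(C)(C)O)CC=C(C)C)c1O | intermediate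
11 | {3-chloro-2,4,6-trihydroxy-5-[(2R)-2-(2-hydroxypropan-2-yl)-5-methylhex-4-en-1-yl]phenyl}(phenyl)methanone | O=C(c1ccccc1)c1c(O)c(Cl)c(O)c(C[C@H](C(C)(C)O)CC=C(C)C)c1O | intermediate
12 | geranyl bromide, (2E)-1-bromo-3,7-dimethylocta-2,6-diene | CC(C)=CCC/C(C)=C/CBr | starting material
13 | (6R)-2-benzoyl-4-chloro-6-[(2E)-3,7-dimethylocta-2,6-dien-1-yl]-3,5-dihydroxy-6-[(2R)-2-(2-hydroxypropan-2-yl)-5-methylhex-4-en-1-yl]cyclohexa-2,4-dien-1-one (quaternary carbon arranged as C5 of 16) | CC(C)=CCC/C(C)=C/C[C@]1(C[C@H](C(C)(C)O)CC=C(C)C)C(=O)C(C(=O)c2ccccc2)=C(O)C(Cl)=C1O | intermediate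
14 | (4S,6RS)-2-benzoyl-6-chloro-4-[(2E)-3,7-dimethylocta-2,6-dien-1-yl]-3-hydroxy-4-[(2R)-2-(2-hydroxypropan-2-yl)-5-methylhex-4-en-1-yl]-6-(3-methylbut-2-en-1-yl)cyclohex-2-ene-1,5-dione (same spatial arrangement at the quaternary carbon as 13; both C–Cl epimers) | CC(C)=CCC/C(C)=C/C[C@]1(C[C@H](C(C)(C)O)CC=C(C)C)C(O)=C(C(=O)c2ccccc2)C(=O)C(Cl)(CC=C(C)C)C1=O | intermediate
15 | (1S,5S,7R)-1-benzoyl-3-chloro-5-[(2E)-3,7-dimethylocta-2,6-dien-1-yl]-8,8-dimethyl-3,7-bis(3-methylbut-2-en-1-yl)bicyclo[3.3.1]nonane-2,4,9-trione, both C3 epimers, C7 prenyl endo (syn to the C2–C4 bridge); the C5 label differs from 16 by priority only | CC(C)=CCC/C(C)=C/C[C@]12C[C@@H](CC=C(C)C)C(C)(C)[C@](C(=O)c3ccccc3)(C1=O)C(=O)C(Cl)(CC=C(C)C)C2=O | intermediate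
16 | CNP0155129.3: (1S,3S,5R,7R)-1-benzoyl-5-[(2E)-3,7-dimethylocta-2,6-dien-1-yl]-8,8-dimethylbicyclo[3.3.1]nonane-2,4,9-trione core in which C7–CH2–CH(S) is bonded endo to C3 and this CH is joined to C3 through CMe2–CH(iPr)(S)–CH2 (cyclopentane) | CC(C)=CCC/C(C)=C/C[C@@]12C[C@H]3C[C@H]4C(C)(C)[C@H](C(C)C)C[C@]4(C1=O)C(=O)[C@@](C(=O)c1ccccc1)(C2=O)C3(C)C | target

**Totals**
Total steps: 9. Longest linear sequence: 9 (steps 1–9 from 1; 9 enters at step 6, 12 and 4 at step 8).

**Steps most likely to fail, with fallbacks**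

Step 9. The C8 cation may end as the O-bound cyclic enol ether or as an elimination product instead of bonding to C1, and the C3 radical may be reduced before it cyclises. The fallback sets out from 14. The acidic triketone enol is methylated with Me3SiCHN2 (toluene–MeOH, 0 °C) to the methyl enol ether F1. The tertiary alcohol of F1 is then ionised with catalytic Me3SiOTf in CH2Cl2 at −78 °C. The enol ether can attack only through C1 (Mukaiyama/Reetz-type tert-alkylation of an enol ether), and the oxocarbenium ion loses its methyl group as methanol on work-up. This comes back to the route at 15, which is isolated and taken through the Bu3SnH stage of step 9.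

Step 8. Geranyl bromide may also attack the chlorine-bearing ring carbon or oxygen, and the prenylation of the chloro-dione may go to oxygen. The fallback sets out from 10 and blocks the free ring carbon with a carboxyl group instead of chlorine.
- Kolbe–Schmitt carboxylation (KHCO3, CO2, H2O, 60 °C) gives the benzoic acid F2.
- Alkylation of the carboxylate with 4 (KHCO3, DMF, rt) gives its prenyl ester F3.
- Geranylation with 12 (LiN(SiMe3)2, toluene–THF) can now dearomatise only the alkyl-bearing carbon, because both other ring carbons carry acyl groups, and gives the dearomatised ester F4.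
- Pd(PPh3)4-catalysed decarboxylative allylation (Tsuji type, THF, rt) moves the prenyl group to C3 with loss of CO2 and gives the C3-prenyl triketone F5.
- N-chlorosuccinimide (MeCN, 0 °C) chlorinates C3 of F5 and comes back to the route at 14.

Step 6. The β-branched hydroxy iodide 8 may react too slowly, alkylate on oxygen or close to an oxetane. The fallback sets out from 6 and postpones the hydration. Iodination of 6 (I2, PPh3, imidazole) gives (S)-lavandulyl iodide F6, which is less hindered and has no hydroxyl group. C-alkylation of 9 (3 equiv, NaOH, H2O–MeOH, 60 °C) with F6 gives the lavandulyl benzophenone F7. Mukaiyama hydration of the isopropenyl group of F7 (Co(acac)2, PhSiH3, O2, THF) then comes back to the route at 10, replacing steps 4–6.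

**Further compounds**
F1 | step 9 | O-methyl enol ether of 14 (OMe on the C9 enol oxygen; same configurations as 14) | CC(C)=CCC/C(C)=C/C[C@]1(C[C@H](C(C)(C)O)CC=C(C)C)C(OC)=C(C(=O)c2ccccc2)C(=O)C(Cl)(CC=C(C)C)C1=O
F2 | step 8 | 3-benzoyl-2,4,6-trihydroxy-5-[(2R)-2-(2-hydroxypropan-2-yl)-5-methylhex-4-en-1-yl]benzoic acid | O=C(c1ccccc1)c1c(O)c(C(=O)O)c(O)c(C[C@H](C(C)(C)O)CC=C(C)C)c1O
F3 | step 8 | 3-methylbut-2-en-1-yl 3-benzoyl-2,4,6-trihydroxy-5-[(2R)-2-(2-hydroxypropan-2-yl)-5-methylhex-4-en-1-yl]benzoate | O=C(c1ccccc1)c1c(O)c(C(=O)OCC=C(C)C)c(O)c(C[C@H](C(C)(C)O)CC=C(C)C)c1O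
F4 | step 8 | analogue of 13 with a (3-methylbut-2-en-1-yloxy)carbonyl group in place of Cl (same configurations as 13) | CC(C)=CCC/C(C)=C/C[C@]1(C[C@H](C(C)(C)O)CC=C(C)C)C(=O)C(C(=O)c2ccccc2)=C(O)C(C(=O)OCC=C(C)C)=C1O
F5 | step 8 | analogue of 13 with a 3-methylbut-2-en-1-yl group in place of Cl (same configurations as 13) | CC(C)=CCC/C(C)=C/C[C@]1(C[C@H](C(C)(C)O)CC=C(C)C)C(=O)C(C(=O)c2ccccc2)=C(O)C(CC=C(C)C)=C1O
F6 | step 6 | (S)-lavandulyl iodide, (3S)-3-(iodomethyl)-2,6-dimethylhepta-1,5-diene | IC[C@H](C(C)=C)CC=C(C)C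
F7 | step 6 | {2,4,6-trihydroxy-3-[(2R)-5-methyl-2-(prop-1-en-2-yl)hex-4-en-1-yl]phenyl}(phenyl)methanone | O=C(c1ccccc1)c1c(O)cc(O)c(C[C@H](C(C)=C)CC=C(C)C)c1O
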